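## Retrosynthetic overview
1. The target comes from its penta-MOM ether by acidic MOM removal, a medium in which 2,3-cis-dihydroflavonols keep their configuration.
2. Key disconnection: pyranone C3–C4. The ring-A formyl carbon is converted into an acyl anion equivalent (NHC Breslow enaminol) and closes onto the neighbouring formyl carbon C3. Both carbons are carbonyl electrophiles by nature. The closure is stereoconvergent at the labile C2 and sets 2S,3R.
3. The dialdehyde comes from a ring-B benzaldehyde, CH2Cl2 (LiCHCl2 as masked formyl anion, C2–C3) and a ring-A salicylaldehyde (O1–C2 by chloro-epoxide opening).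
4. The ring-B benzaldehyde comes from an exo-selective VANOL-borate Diels–Alder reaction of a 2'-hydroxychalcone with an aryl diene, which sets 3''R,4''R,5''S.
5. Ring order: cyclohexene first, pyranone ring C last. The chalcone is made by Claisen–Schmidt condensation and the diene by Heck reaction of 5-bromosalicylaldehyde with isoprene.

Assumption: the hands of VANOL in step 6 and of the triazolium salt are assigned from the usual shielding models; if either induces the opposite sense, its commercial antipode is used and nothing else changes.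

Locants: C2, C3, C4 and O1 are the pyranone (flavanonol) atoms. C1''–C6'' is the cyclohexene, where C1'' bears CH3, C3'' the ring-B aryl, C4'' the aroyl and C5'' the resorcinol aryl. The target is (2S,3R)-2,3-cis and (3''R,4''R,5''S)-all-trans.

## Route

Step 1
Reactants: 1 2,4-dihydroxyacetophenone
Product: 2 1-[2-hydroxy-4-(methoxymethoxy)phenyl]ethan-1-one
Conditions: MOMCl (1.1 equiv), K2CO3, acetone, 0 °C to rt
Reagents that add atoms: chloromethyl methyl ether (MOMCl), COCCl
Why: Williamson-type O-alkylation in which the 2-OH, hydrogen-bonded to the ketone, stays free for the later boron chelation; no stereocentre is formed.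

Step 2
Reactants: 3 2,4-dihydroxybenzaldehyde
Product: 4 2,4-bis(methoxymethoxy)benzaldehyde
Conditions: MOMCl (3 equiv), K2CO3, acetone, reflux
Reagents that add atoms: chloromethyl methyl ether (MOMCl), COCCl
Why: Exhaustive Williamson-type O-alkylation, where excess reagent and heat also alkylate the chelated 2-OH; no stereocentre is formed.

Step 3
Reactants: 2 1-[2-hydroxy-4-(methoxymethoxy)phenyl]ethan-1-one; 4 2,4-bis(methoxymethoxy)benzaldehyde
Product: 5 (E)-3-[2,4-bis(methoxymethoxy)phenyl]-1-[2-hydroxy-4-(methoxymethoxy)phenyl]prop-2-en-1-one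
Conditions: KOH, EtOH–H2O, rt, 36 h
Reagents that add atoms: none
Why: Claisen–Schmidt condensation; MOM ethers tolerate hydroxide, and the conjugated E-enone formed here later fixes the C4''/C5'' trans relationship.

Step 4
Reactants: 6 5-bromo-2-hydroxybenzaldehyde
Product: 7 5-bromo-2-(methoxymethoxy)benzaldehyde
Conditions: MOMCl (1.5 equiv), K2CO3, acetone, reflux
Reagents that add atoms: chloromethyl methyl ether (MOMCl), COCCl
Why: Williamson-type O-alkylation; capping the ring-B phenol prevents lactol and benzofuran formation once C3 is a formyl group.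

Step 5
Reactants: 7 5-bromo-2-(methoxymethoxy)benzaldehyde; 8 isoprene
Product: 9 2-(methoxymethoxy)-5-[(1E)-3-methylbuta-1,3-dien-1-yl]benzaldehyde
Conditions: Pd(OAc)2 (5 mol %), P(o-tol)3 (12 mol %), Et3N (2 equiv), 8 (6 equiv), BHT, MeCN, sealed tube, 100 °C
Reagents that add atoms: none
Why: Mizoroki–Heck reaction in which aryl-palladium adds to the unsubstituted vinyl terminus of isoprene and syn beta-hydride elimination gives the conjugated E-diene.

Step 6
Reactants: 5 the chalcone; 9 the aryl diene
Product: 10 5-[(1R,5S,6R)-5-[2,4-bis(methoxymethoxy)phenyl]-6-[2-hydroxy-4-(methoxymethoxy)benzoyl]-3-methylcyclohex-2-en-1-yl]-2-(methoxymethoxy)benzaldehyde (all-trans exo adduct; 3''R,4''R,5''S)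
Conditions: (S)-VANOL [(S)-3,3'-diphenyl-2,2'-binaphthalene-1,1'-diol] (1.2 equiv), B(OPh)3 (1.1 equiv), 5 Å MS, PhCF3, rt, 1 h; then 9 (1.3 equiv), 40 °C, 48 h; aqueous work-up, chromatography
Reagents that add atoms: none
Why: Chiral-borate-promoted normal-demand Diels–Alder reaction, with stereocontrol as follows.
- Chelation of the free ortho-hydroxy ketone of 5 lowers the LUMO and blocks one enone face, which sets 4''R,5''S.
- Ortho/para regiochemistry places the ring-B aryl next to the aroyl group.
- The E-enone gives C4''/C5'' trans.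
- The bulky borate-bound aroyl group sits exo, so C3''/C4'' are trans (3''R).
- The minor endo isomer is removed on silica.

Step 7
Reactants: 10 the all-trans adduct aldehyde; 11 dichloromethane
Product: 12 dichloromethyl carbinol: the CHO of 10 becomes CH(OH)CHCl2 (both carbinol epimers; 3''R,4''R,5''S unchanged)
Conditions: 11 (6 equiv), LDA (3.2 equiv, added slowly), THF, −90 °C; AcOH quench at −90 °C
Reagents that add atoms: none
Why: Carbenoid 1,2-addition of dichloromethyllithium, a masked formyl anion, to the aldehyde. The hindered ketone is switched off as its chelated lithium phenoxide, C4'' already holds its most stable configuration, and the new carbinol centre is erased later.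

Step 8
Reactants: 3 2,4-dihydroxybenzaldehyde
Product: 13 2-hydroxy-4-(methoxymethoxy)benzaldehyde
Conditions: MOMCl (1.05 equiv), K2CO3, acetone, 0 °C to rt
Reagents that add atoms: chloromethyl methyl ether (MOMCl), COCCl
Why: Regioselective Williamson-type O-alkylation of the more acidic, non-chelated 4-OH, which leaves the 2-OH that becomes O1.

Step 9
Reactants: 12 the dichloromethyl carbinol; 13 2-hydroxy-4-(methoxymethoxy)benzaldehyde
Product: 15 dialdehyde 2-[1-aryl-2-oxoethoxy]-4-(methoxymethoxy)benzaldehyde in which aryl is ring B of 10 (both C2 epimers), via chloro-epoxide 14 (not isolated)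
Conditions: 13 (3 equiv), Cs2CO3 (3 equiv), 4 Å MS, DMF, 0 °C to rt; quick silica plug, used at once
Reagents that add atoms: none
Why: Proposed new method: an aldehyde-level Jocic–Reeve reaction in which base closes 12 to chloro-epoxide 14, the phenoxide of 13 (in excess, to outcompete the hindered chelated phenol of 12) opens it by SN2 attack at the benzylic carbon, and the resulting alpha-chloro alkoxide expels chloride to reveal the formyl group; the closest known reaction type is the Jocic–Reeve/Corey–Link conversion of trichloromethyl carbinols into alpha-aryloxy acids through gem-dichloro-epoxides, and the C2 configuration is irrelevant because step 10 resets it.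

Step 10
Reactants: 15 the dialdehyde
Product: 18 penta-MOM (2S,3R)-cis-flavanonol adduct (3''R,4''R,5''S), via enol 16 (not isolated), via Breslow enaminol 17 (not isolated)
Conditions: (5aR,10bS)-2-(pentafluorophenyl)-5a,10b-dihydro-4H,6H-indeno[2,1-b][1,2,4]triazolo[4,3-d][1,4]oxazin-2-ium tetrafluoroborate (20 mol %), iPr2NEt (30 mol %), LiCl (2 equiv), 4 Å MS, THF, 0 °C to rt; AcOH quench at full conversion
Reagents that add atoms: none
Why: Proposed new method: a stereoconvergent (dynamic kinetic) NHC-catalysed intramolecular crossed benzoin reaction; the closest known reaction types are the NHC aldehyde–ketone benzoin cyclisation to 3-hydroxychroman-4-ones, the dynamic kinetic benzoin cyclisation of racemisable beta-keto esters and cooperative NHC/Lewis acid catalysis, and the mechanistic reasoning is as follows.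
- The carbene adds to the unhindered, ortho-alkoxy-activated ring-A aldehyde, not to the alpha,alpha-disubstituted one, and gives Breslow enaminol 17. C4 thereby changes from an electrophile into an acyl anion equivalent.
- C2 epimerises freely through enol 16 under the amine base, so both epimers of 15 feed one product.
- The aminoindanol wall exposes the Si face of the C3 formyl group, which gives 3R.
- Li+ bridging O1 and the formyl oxygen enforces the Cram-chelate rotamer, with the ring-B aryl anti to the forming bond. The 3-O is then pseudoaxial and the 2-aryl pseudoequatorial, which is 2,3-cis, so only the (2S)-epimer closes fast.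
- The ketol is far less acidic than 15 and is not epimerised.

Step 11
Reactants: 18 the penta-MOM cis-flavanonol adduct
Product: 19 target CNP0219853.2, (2S,3R,3''R,4''R,5''S)
Conditions: conc. HCl (cat.), MeOH–THF, 0 to 35 °C, stopped at full conversion; work-up kept below pH 5; reversed-phase purification (0.1% HCO2H)
Reagents that add atoms: none
Why: Acid-catalysed acetal exchange (MOM methanolysis); dihydroflavonols isomerise through phenoxide/quinone-methide ring opening in neutral-to-basic media but hold their configuration at low pH, so the contra-thermodynamic 2,3-cis unit and the all-trans cyclohexene are kept.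

## Compound list
1 | 2,4-dihydroxyacetophenone | CC(=O)c1ccc(O)cc1O | starting material
2 | 1-[2-hydroxy-4-(methoxymethoxy)phenyl]ethan-1-one | CC(=O)c1ccc(OCOC)cc1O | intermediate
3 | 2,4-dihydroxybenzaldehyde | O=Cc1ccc(O)cc1O | starting material
4 | 2,4-bis(methoxymethoxy)benzaldehyde | O=Cc1ccc(OCOC)cc1OCOC | intermediate
5 | (E)-chalcone, 2'-OH free, 4',2,4-tris-MOM | O=C(/C=C/c1ccc(OCOC)cc1OCOC)c1ccc(OCOC)cc1O | intermediate
6 | 5-bromo-2-hydroxybenzaldehyde | O=Cc1cc(Br)ccc1O | starting material
7 | 5-bromo-2-(methoxymethoxy)benzaldehyde | O=Cc1cc(Br)ccc1OCOC | intermediate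
8 | isoprene | C=CC(C)=C | starting material
9 | 2-(methoxymethoxy)-5-[(1E)-3-methylbuta-1,3-dien-1-yl]benzaldehyde | C=C(C)/C=C/c1ccc(OCOC)c(C=O)c1 | intermediate
10 | all-trans exo Diels–Alder adduct aldehyde (3''R,4''R,5''S) | CC1=C[C@@H](c2ccc(OCOC)c(C=O)c2)[C@H](C(=O)c2ccc(OCOC)cc2O)[C@@H](c2ccc(OCOC)cc2OCOC)C1 | intermediate
11 | dichloromethane | ClCCl | starting material
12 | dichloromethyl carbinol of 10 (carbinol epimers) | CC1=C[C@@H](c2ccc(OCOC)c(C(O)C(Cl)Cl)c2)[C@H](C(=O)c2ccc(OCOC)cc2O)[C@@H](c2ccc(OCOC)cc2OCOC)C1 | intermediate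
13 | 2-hydroxy-4-(methoxymethoxy)benzaldehyde | O=Cc1ccc(OCOC)cc1O | intermediate
14 | chloro-epoxide (3-chlorooxiran-2-yl on ring B), not isolated | CC1=C[C@@H](c2ccc(OCOC)c(C3OC3Cl)c2)[C@H](C(=O)c2ccc(OCOC)cc2O)[C@@H](c2ccc(OCOC)cc2OCOC)C1 | intermediate
15 | dialdehyde (alpha-aryloxy arylacetaldehyde tethered to the ring-A aldehyde; C2 epimers) | CC1=C[C@@H](c2ccc(OCOC)c(C(C=O)Oc3cc(OCOC)ccc3C=O)c2)[C@H](C(=O)c2ccc(OCOC)cc2O)[C@@H](c2ccc(OCOC)cc2OCOC)C1 | intermediate
16 | C2=C3 enol of 15, not isolated | CC1=C[C@@H](c2ccc(OCOC)c(C(=CO)Oc3cc(OCOC)ccc3C=O)c2)[C@H](C(=O)c2ccc(OCOC)cc2O)[C@@H](c2ccc(OCOC)cc2OCOC)C1 | intermediate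
17 | Breslow enaminol of the ring-A aldehyde, reactive (2S)-epimer, not isolated | CC1=C[C@@H](c2ccc(OCOC)c([C@@H](C=O)Oc3cc(OCOC)ccc3C(O)=C3N(c4c(F)c(F)c(F)c(F)c4F)N=C4CO[C@@H]5Cc6ccccc6[C@@H]5N34)c2)[C@H](C(=O)c2ccc(OCOC)cc2O)[C@@H](c2ccc(OCOC)cc2OCOC)C1 | intermediate
18 | penta-MOM (2S,3R)-cis-flavanonol adduct | CC1=C[C@@H](c2ccc(OCOC)c([C@@H]3Oc4cc(OCOC)ccc4C(=O)[C@@H]3O)c2)[C@H](C(=O)c2ccc(OCOC)cc2O)[C@@H](c2ccc(OCOC)cc2OCOC)C1 | intermediate
19 | CNP0219853.2 | CC1=C[C@@H](c2ccc(O)c([C@@H]3Oc4cc(O)ccc4C(=O)[C@@H]3O)c2)[C@H](C(=O)c2ccc(O)cc2O)[C@@H](c2ccc(O)cc2O)C1 | target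

## Step count
Total steps: 11. Longest linear sequence: 7 (steps 4, 5, 6, 7, 9, 10, 11).

## Steps most likely to fail

**Step 10 (key ring closure).**
- The dipole-minimised closure may win and give the 2,3-trans ketol.
- The carbene may attack the aliphatic aldehyde, which leads to aryloxide expulsion or to the 4-hydroxy-3-one regioisomer.
- An intramolecular aldol reaction to a dihydrobenzofuranol may compete.

The fallback sets out from 15 and comes back at 18. Compound 15 is closed with the antipodal (5aS,10bR) triazolium salt and no LiCl. Catalyst preference (Re face, 3S) and the intrinsic trans closure then reinforce each other and give the (2S,3S)-trans ketol F1. C3 is inverted by Mitsunobu reaction (ClCH2CO2H, PPh3, DIAD, toluene, 0 °C), an SN2 displacement at the alpha-keto carbon, to give the (2S,3R)-cis chloroacetate F2. Thiourea with 2,6-lutidine in MeOH at rt removes the ester without a strong base and delivers 18.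

**Step 9 (chloro-epoxide etherification).**
- The electron-rich chloro-epoxide may rearrange or hydrolyse before the weakly nucleophilic phenoxide arrives.
- The product may undergo aldol reaction under carbonate.

The fallback sets out from 10, skips steps 7 and 9, and comes back at 15. Corey–Chaykovsky methylenation (Me3SI, NaH, DMSO–THF, 0 °C) gives the aryl oxirane F3. Lewis-acid-promoted benzylic opening with 13 (Sc(OTf)3 5 mol %, CH2Cl2, −20 °C) gives the 2-aryloxy-2-arylethanol F4. Buffered Dess–Martin oxidation (NaHCO3, CH2Cl2, 0 °C) gives 15.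

**Step 6 (cycloaddition).** A diene aryl group without ortho substituents may favour the endo adduct, which is the C3'' epimer and cannot be corrected by epimerisation.

The fallback sets out from 5 and 7, skips step 5, and comes back at 10.
- 3-Methylbut-2-enal with isopropenyl acetate (TsOH cat.) gives the dienyl acetate F5.
- F5 reacts with 5 under a VANOL borate (the enantiomer that leads to F6) in its naturally preferred endo mode to give the allylic acetate F6, in which the 3''-OAc is cis to the aroyl group.
- Compound 7 is borylated (B2pin2, Pd(dppf)Cl2, KOAc, dioxane, 80 °C) to the aryl boronate F7.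
- Pd(PPh3)4-catalysed allylic arylation of F6 with F7 (K3PO4, THF–H2O, rt) proceeds with net inversion. Ionisation by zerovalent palladium is anti to the acetate, and the aryl group is delivered from the metal at the less hindered allyl terminus. This places ring B trans to the aroyl group and gives 10.

## Further compounds
F1 | step 10 | penta-MOM (2S,3S)-trans-flavanonol adduct | CC1=C[C@@H](c2ccc(OCOC)c([C@@H]3Oc4cc(OCOC)ccc4C(=O)[C@H]3O)c2)[C@H](C(=O)c2ccc(OCOC)cc2O)[C@@H](c2ccc(OCOC)cc2OCOC)C1
F2 | step 10 | penta-MOM (2S,3R)-cis-flavanonol 3-O-chloroacetate | CC1=C[C@@H](c2ccc(OCOC)c([C@@H]3Oc4cc(OCOC)ccc4C(=O)[C@@H]3OC(=O)CCl)c2)[C@H](C(=O)c2ccc(OCOC)cc2O)[C@@H](c2ccc(OCOC)cc2OCOC)C1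
F3 | step 9 | aryl oxirane from 10 (epoxide epimers) | CC1=C[C@@H](c2ccc(OCOC)c(C3CO3)c2)[C@H](C(=O)c2ccc(OCOC)cc2O)[C@@H](c2ccc(OCOC)cc2OCOC)C1
F4 | step 9 | 2-aryloxy-2-arylethanol (C2 epimers) | CC1=C[C@@H](c2ccc(OCOC)c(C(CO)Oc3cc(OCOC)ccc3C=O)c2)[C@H](C(=O)c2ccc(OCOC)cc2O)[C@@H](c2ccc(OCOC)cc2OCOC)C1
F5 | step 6 | (E)-3-methylbuta-1,3-dien-1-yl acetate | CC(=C)/C=C/OC(C)=O
F6 | step 6 | endo adduct, allylic acetate with 3''-OAc cis to the aroyl group | CC1=C[C@H](OC(C)=O)[C@H](C(=O)c2ccc(OCOC)cc2O)[C@@H](c2ccc(OCOC)cc2OCOC)C1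
F7 | step 6 | 2-(methoxymethoxy)-5-(4,4,5,5-tetramethyl-1,3,2-dioxaborolan-2-yl)benzaldehyde | O=Cc1cc(B2OC(C)(C)C(C)(C)O2)ccc1OCOC
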